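The target, (3S,5R,8S,3'R,6'R)-5,8-epoxy-5,8-dihydro-β,ε-carotene-3,3'-diol, is cut at the two sp2–sp2 single bonds C10–C11 and C10'–C11', which flank a C2-symmetric all-E pentaene (C11 to C11'). One palladium-catalysed one-pot operation joins three pieces: a Stille coupling at the tin end of a tin/boron pentaene with the ε-end dienyl iodide, then, after base is added, a Suzuki–Miyaura coupling at the boron end with the furanoid alkenyl iodide. The never-acidic medium spares the bis-allylic C5–O–C8 ether of the dihydrofuran ring, and both couplings retain alkene geometry. The precursors are iodides 14 and 25, both with free hydroxyls, and stannyl boronate 7.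

Key step: step 17

Remark on the chemistry: (R)-(+)-α-ionone (8) and (4R,6R)-actinol (15) are assumed to be purchasable in enantiopure form; they supply C6' and C3, and all other stereocentres are made in the route.

**Pentaene linchpin**

Step 1
Reactants: 1 dibromomethane; 2 tributyltin chloride
Product: 3 (dibromomethyl)tributylstannane
Conditions: 1, LiN(i-Pr)2, THF/Et2O, −95 °C; then 2, −95 °C → rt
Reagents that add atoms: none
Why: Deprotonation of dibromomethane below −90 °C gives the carbenoid LiCHBr2, which is stable at that temperature and is trapped by nucleophilic substitution at tin (carbenoid stannylation).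

Step 2
Reactants: 4 (2E,4E,6E)-2,7-dimethylocta-2,4,6-trienedial (3 equiv); 5 2-(dichloromethyl)pinacolborane
Product: 6 boryl tetraenal
Conditions: CrCl2 (8 equiv), LiI (4 equiv), THF, rt, dark; excess 4 recovered by chromatography
Reagents that add atoms: none
Why: Takai–Utimoto olefination, in which halogen exchange with LiI and reduction by divalent chromium give a geminal dichromium species that adds to one aldehyde group and eliminates to the E-alkenyl boronate; the two ends of 4 are equivalent and its excess should limit double olefination.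

Step 3
Reactants: 6 boryl tetraenal; 3 (dibromomethyl)tributylstannane
Product: 7 stannyl boryl pentaene
Conditions: CrCl2 (10 equiv), LiI (4 equiv), THF/DMF, rt, dark; chromatography on Et3N-deactivated silica
Reagents that add atoms: none
Why: The same chromium-mediated Takai-type olefination with the stannyl gem-dihalide should homologate the remaining aldehyde to the E-alkenylstannane, and the neutral medium leaves the pinacol boronate untouched.

**ε-End iodide**

Step 4
Reactants: 8 (R)-α-ionone
Product: 10 (R)-enyne, via enol phosphate 9 (not isolated)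
Conditions: LiN(i-Pr)2 (1.05 equiv), THF, −78 °C; ClP(O)(OEt)2, −78 °C → rt; then LiN(i-Pr)2 (2.3 equiv), THF, −78 °C → rt
Reagents that add atoms: none
Why: Kinetic deprotonation at the methyl group, O-phosphorylation and base-induced elimination of diethyl phosphate convert the methyl ketone into the terminal alkyne (Negishi alkyne synthesis from methyl ketones), and the cross-conjugated kinetic enolate leaves the C6' hydrogen and the C7'=C8' geometry in place.

Step 5
Reactants: 10 (R)-enyne
Product: 12 (R)-dienyl iodide, via alkenylalane 11 (not isolated)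
Conditions: AlMe3 (3 equiv), Cp2ZrCl2 (0.25 equiv), CH2Cl2, 0 °C → rt; then I2, THF, −30 → 0 °C
Reagents that add atoms: trimethylaluminium C[Al](C)C; iodine II
Why: Zirconium-catalysed syn-carboalumination of the terminal alkyne (Negishi carboalumination) places methyl on C9' and aluminium on C10', and iodinolysis of the C–Al bond with retention gives the (E)-iodide.

Step 6
Reactants: 12 (R)-dienyl iodide
Product: 13 3'-oxo dienyl iodide
Conditions: CrO3, 3,5-dimethylpyrazole, CH2Cl2, −20 °C
Reagents that add atoms: chromium trioxide O=[Cr](=O)=O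
Why: Allylic C–H oxidation by the CrO3·3,5-dimethylpyrazole complex should convert the only allylic methylene, the ring CH2 at C3' next to the trisubstituted C4'=C5' bond, into the enone, as is established for α-ionone-type rings; the allylic methyls and the hindered tertiary C6'–H react more slowly and the alkenyl iodide is inert to hexavalent chromium.

Step 7
Reactants: 13 3'-oxo dienyl iodide
Product: 14 ε-end dienyl iodide (3'R,6'R)
Conditions: LiBH(s-Bu)3 (L-Selectride), THF, −78 °C; then H2O
Reagents that add atoms: none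
Why: Substrate-controlled 1,2-reduction of the β,β-disubstituted enone by the bulky borohydride: with the side chain pseudoaxial at C6', hydride should arrive on the face away from the axial C1' methyl, which lies opposite to the side chain, so the new C3' hydroxyl is expected trans to the C6' substituent (3'R), and any cis epimer is removed by chromatography.

**Furanoid iodide**

Step 8
Reactants: 15 (4R,6R)-actinol
Product: 16 silyl ether of actinol
Conditions: TBSCl, imidazole, DMF, rt
Reagents that add atoms: tert-butyldimethylsilyl chloride CC(C)(C)[Si](C)(C)Cl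
Why: Imidazole-promoted silylation of the secondary alcohol protects O3 for the strongly basic and acidic steps that follow.

Step 9
Reactants: 16 silyl ether of actinol
Product: 17 enol triflate
Conditions: LiN(i-Pr)2, THF, −78 °C; PhNTf2, −78 °C → rt
Reagents that add atoms: N-phenylbis(trifluoromethanesulfonimide) FC(F)(F)S(=O)(=O)N(c1ccccc1)S(=O)(=O)C(F)(F)F
Why: The ketone can enolise only towards C5, so enolate O-triflation gives a single tetrasubstituted enol triflate; the C5 stereocentre of 16 is removed on purpose and set again in step 11.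

Step 10
Reactants: 17 enol triflate
Product: 18 allylic alcohol
Conditions: Bu3SnCH2OH, Pd(PPh3)4 (10 mol %), LiCl, 1,4-dioxane, 100 °C
Reagents that add atoms: (tributylstannyl)methanol OC[Sn](CCCC)(CCCC)CCCC
Why: Stille coupling of the enol triflate with the hydroxymethylstannane (oxidative addition to C–OTf assisted by chloride, transfer of CH2OH from tin, reductive elimination) installs C7 as the allylic alcohol needed for a directed epoxidation.

Step 11
Reactants: 18 allylic alcohol
Product: 19 epoxy alcohol
Conditions: Ti(OiPr)4 (0.2 equiv), D-(−)-diethyl tartrate (0.25 equiv), t-BuOOH, 4 Å molecular sieves, CH2Cl2, −20 °C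
Reagents that add atoms: tert-butyl hydroperoxide CC(C)(C)OO
Why: Sharpless asymmetric epoxidation, in which the titanium tartrate complex binds the allylic hydroxyl and delivers oxygen to one face of the tetrasubstituted C5=C6 bond under reagent control; the D-(−)-tartrate should direct oxygen to the face opposite the C3 silyloxy group and so set C5 (R) and C6 together.

Step 12
Reactants: 19 epoxy alcohol
Product: 20 epoxy aldehyde
Conditions: Dess–Martin periodinane, NaHCO3, CH2Cl2, 0 °C → rt
Reagents that add atoms: none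
Why: Dess–Martin oxidation of the primary alcohol under buffered conditions; the aldehyde has no α-hydrogen, so the epoxide stereocentres are not at risk.

Step 13
Reactants: 20 epoxy aldehyde
Product: 21 epoxy enyne
Conditions: [Ph3PCH2C≡CSiMe3]Br, n-BuLi, THF, −78 → 0 °C
Reagents that add atoms: [3-(trimethylsilyl)prop-2-yn-1-yl]triphenylphosphonium bromide C[Si](C)(C)C#CC[P+](c1ccccc1)(c1ccccc1)c1ccccc1.[Br-]
Why: Wittig olefination of the hindered, non-enolisable aldehyde with the semistabilised propargyl ylide builds C7=C8 and brings in C9 and C10 as a silyl-capped alkyne; a 7E/7Z mixture is expected and is of no consequence because C8 becomes sp3 in step 14.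

Step 14
Reactants: 21 epoxy enyne
Product: 22 furanoid silyl alkyne (8S)
Conditions: camphorsulfonic acid (cat.), CH2Cl2, 0 °C; Et3N quench; chromatography on Et3N-deactivated silica
Reagents that add atoms: none
Why: Acid-catalysed epoxide-to-furanoid rearrangement: protonation opens the C6–O bond to an allyl cation (C6–C7–C8) stabilised by the alkyne and the C5 oxygen recloses on C8 to the 2,5-dihydrofuran with C5 untouched; the two faces at C8 are not differentiated, so both C8 epimers are expected, the (8S) epimer is separated by chromatography and the (8R) epimer is re-equilibrated under the same conditions, while the O3 silyl ether prevents a competing 3,6-ether closure.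

Step 15
Reactants: 22 furanoid silyl alkyne (8S)
Product: 23 furanoid alkynol
Conditions: Bu4NF, THF, 0 °C → rt
Reagents that add atoms: none
Why: Fluoride-mediated desilylation cleaves the O–Si bond of the secondary silyl ether and the C–Si bond of the alkynylsilane in one operation, under basic conditions that the furanoid ether tolerates.

Step 16
Reactants: 23 furanoid alkynol
Product: 25 furanoid alkenyl iodide, via alkenylalane 24 (not isolated)
Conditions: AlMe3 (4 equiv), Cp2ZrCl2 (0.2 equiv), H2O (1 equiv), CH2Cl2, −23 °C; then I2, THF, −23 → 0 °C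
Reagents that add atoms: trimethylaluminium C[Al](C)C; iodine II
Why: After the hydroxyl is converted into its aluminium alkoxide, zirconium-catalysed syn-carboalumination of the terminal alkyne (Negishi carboalumination, water-accelerated so that it runs at −23 °C and exposes the Lewis-acid-sensitive C8–O bond only briefly) and iodinolysis with retention give the (E)-alkenyl iodide without involving C8.

**Key step**

Step 17
Reactants: 14 ε-end dienyl iodide; 7 stannyl boryl pentaene; 25 furanoid alkenyl iodide
Product: 27 target (3S,5R,8S,3'R,6'R)-5,8-epoxy-5,8-dihydro-β,ε-carotene-3,3'-diol, via heptaenyl boronate 26 (not isolated)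
Conditions: 14, 7, Pd2(dba)3 (5 mol %), AsPh3 (40 mol %), THF/DMF, 40 °C, argon, dark; then 25, Cs2CO3, H2O, rt
Reagents that add atoms: none
Why: Zerovalent palladium ligated by AsPh3 adds oxidatively to the C10'–I bond of 14, transmetalates with the alkenylstannane end of 7 under base-free conditions, in which the pinacol boronate is not activated, and reductively eliminates to forge C10'–C11' (Stille coupling); once 25, Cs2CO3 and water are added, the boronate of 26 forms its ate complex and enters a second cycle with the C10–I bond of 25, forging C10–C11 (Suzuki–Miyaura coupling). The closest known reaction type is the one-pot sequential Stille/Suzuki–Miyaura union of tin/boron hetero-bis-metallated polyenes with two different alkenyl iodides. No ring is closed and no stereocentre is created, so all five stereocentres are carried in unchanged from 14 and 25. The selectivities needed are tin-before-boron chemoselectivity, secured by withholding base in the first stage, and retention of every alkene geometry, secured by the stereospecific oxidative addition, transmetalation and reductive elimination at sp2 carbon. Because the C11–C11' pentaene is C2-symmetric, either metal terminus may meet either end group, and the acid-labile iodide 25 enters only in the basic second stage, which keeps its C5–O–C8 ether away from Bu3SnI in a neutral medium.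

**Compound list**

1 | dibromomethane | BrCBr | starting material
2 | tributyltin chloride | CCCC[Sn](CCCC)(CCCC)Cl | starting material
3 | (dibromomethyl)tributylstannane | CCCC[Sn](CCCC)(CCCC)C(Br)Br | intermediate
4 | (2E,4E,6E)-2,7-dimethylocta-2,4,6-trienedial | O=C/C(C)=C/C=C/C=C(C)/C=O | starting material
5 | 2-(dichloromethyl)-4,4,5,5-tetramethyl-1,3,2-dioxaborolane | ClC(Cl)B1OC(C)(C)C(C)(C)O1 | starting material
6 | (2E,4E,6E,8E)-2,7-dimethyl-9-(4,4,5,5-tetramethyl-1,3,2-dioxaborolan-2-yl)nona-2,4,6,8-tetraenal | O=C/C(C)=C/C=C/C=C(C)/C=C/B1OC(C)(C)C(C)(C)O1 | intermediate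
7 | tributyl[(1E,3E,5E,7E,9E)-3,8-dimethyl-10-(4,4,5,5-tetramethyl-1,3,2-dioxaborolan-2-yl)deca-1,3,5,7,9-pentaen-1-yl]stannane | CCCC[Sn](CCCC)(CCCC)/C=C/C(C)=C/C=C/C=C(C)/C=C/B1OC(C)(C)C(C)(C)O1 | intermediate
8 | (R)-α-ionone, (3E)-4-[(1R)-2,6,6-trimethylcyclohex-2-en-1-yl]but-3-en-2-one | CC1=CCCC(C)(C)[C@H]1/C=C/C(C)=O | starting material
9 | diethyl (3E)-4-[(1R)-2,6,6-trimethylcyclohex-2-en-1-yl]buta-1,3-dien-2-yl phosphate (not isolated) | CC1=CCCC(C)(C)[C@H]1/C=C/C(=C)OP(=O)(OCC)OCC | intermediate
10 | (6R)-6-[(1E)-but-1-en-3-yn-1-yl]-1,5,5-trimethylcyclohex-1-ene | CC1=CCCC(C)(C)[C@H]1/C=C/C#C | intermediate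
11 | dimethyl{(1E,3E)-2-methyl-4-[(1R)-2,6,6-trimethylcyclohex-2-en-1-yl]buta-1,3-dien-1-yl}alane (not isolated) | CC1=CCCC(C)(C)[C@H]1/C=C/C(C)=C/[Al](C)C | intermediate
12 | (6R)-6-[(1E,3E)-4-iodo-3-methylbuta-1,3-dien-1-yl]-1,5,5-trimethylcyclohex-1-ene | CC1=CCCC(C)(C)[C@H]1/C=C/C(C)=C/I | intermediate
13 | (4R)-4-[(1E,3E)-4-iodo-3-methylbuta-1,3-dien-1-yl]-3,5,5-trimethylcyclohex-2-en-1-one | CC1=CC(=O)CC(C)(C)[C@H]1/C=C/C(C)=C/I | intermediate
14 | (1R,4R)-4-[(1E,3E)-4-iodo-3-methylbuta-1,3-dien-1-yl]-3,5,5-trimethylcyclohex-2-en-1-ol (hydroxyl and side chain trans) | CC1=C[C@H](O)CC(C)(C)[C@H]1/C=C/C(C)=C/I | intermediate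
15 | (4R,6R)-4-hydroxy-2,2,6-trimethylcyclohexan-1-one (actinol) | C[C@@H]1C[C@@H](O)CC(C)(C)C1=O | starting material
16 | (4R,6R)-4-(tert-butyldimethylsilyloxy)-2,2,6-trimethylcyclohexan-1-one | C[C@@H]1C[C@@H](O[Si](C)(C)C(C)(C)C)CC(C)(C)C1=O | intermediate
17 | (4R)-4-(tert-butyldimethylsilyloxy)-2,6,6-trimethylcyclohex-1-en-1-yl trifluoromethanesulfonate | CC1=C(OS(=O)(=O)C(F)(F)F)C(C)(C)C[C@H](O[Si](C)(C)C(C)(C)C)C1 | intermediate
18 | [(4R)-4-(tert-butyldimethylsilyloxy)-2,6,6-trimethylcyclohex-1-en-1-yl]methanol | CC1=C(CO)C(C)(C)C[C@H](O[Si](C)(C)C(C)(C)C)C1 | intermediate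
19 | [(1R,4S,6R)-4-(tert-butyldimethylsilyloxy)-2,2,6-trimethyl-7-oxabicyclo[4.1.0]heptan-1-yl]methanol (epoxide anti to the silyloxy group) | OC[C@@]12O[C@]1(C)C[C@@H](O[Si](C)(C)C(C)(C)C)CC2(C)C | intermediate
20 | (1S,4S,6R)-4-(tert-butyldimethylsilyloxy)-2,2,6-trimethyl-7-oxabicyclo[4.1.0]heptane-1-carbaldehyde | O=C[C@@]12O[C@]1(C)C[C@@H](O[Si](C)(C)C(C)(C)C)CC2(C)C | intermediate
21 | (1S,4S,6R)-4-(tert-butyldimethylsilyloxy)-2,2,6-trimethyl-1-[(1E)-4-(trimethylsilyl)but-1-en-3-yn-1-yl]-7-oxabicyclo[4.1.0]heptane (7E shown; the 7Z isomer may accompany it and converges in step 14) | C[Si](C)(C)C#C/C=C/[C@@]12O[C@]1(C)C[C@@H](O[Si](C)(C)C(C)(C)C)CC2(C)C | intermediate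
22 | tert-butyldimethyl{[(2S,6S,7aR)-4,4,7a-trimethyl-2-[(trimethylsilyl)ethynyl]-2,4,5,6,7,7a-hexahydro-1-benzofuran-6-yl]oxy}silane (carotenoid 3S,5R,8S) | C[Si](C)(C)C#C[C@@H]1C=C2C(C)(C)C[C@H](O[Si](C)(C)C(C)(C)C)C[C@@]2(C)O1 | intermediate
23 | (2S,6S,7aR)-2-ethynyl-4,4,7a-trimethyl-2,4,5,6,7,7a-hexahydro-1-benzofuran-6-ol | C#C[C@@H]1C=C2C(C)(C)C[C@H](O)C[C@@]2(C)O1 | intermediate
24 | dimethylaluminium alkoxide of the (E)-2-(dimethylalanyl)-1-methylethenyl furanoid (not isolated) | C[Al](C)/C=C(\C)[C@@H]1C=C2C(C)(C)C[C@H](O[Al](C)C)C[C@@]2(C)O1 | intermediate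
25 | (2S,6S,7aR)-2-[(1E)-1-iodoprop-1-en-2-yl]-4,4,7a-trimethyl-2,4,5,6,7,7a-hexahydro-1-benzofuran-6-ol | I/C=C(\C)[C@@H]1C=C2C(C)(C)C[C@H](O)C[C@@]2(C)O1 | intermediate
26 | (1R,4R)-3,5,5-trimethyl-4-[(1E,3E,5E,7E,9E,11E,13E)-3,7,12-trimethyl-14-(4,4,5,5-tetramethyl-1,3,2-dioxaborolan-2-yl)tetradeca-1,3,5,7,9,11,13-heptaen-1-yl]cyclohex-2-en-1-ol (not isolated) | CC1=C[C@H](O)CC(C)(C)[C@H]1/C=C/C(C)=C/C=C/C(C)=C/C=C/C=C(C)/C=C/B1OC(C)(C)C(C)(C)O1 | intermediate
27 | (3S,5R,8S,3'R,6'R)-5,8-epoxy-5,8-dihydro-β,ε-carotene-3,3'-diol, all-E | CC1=C[C@H](O)CC(C)(C)[C@H]1/C=C/C(C)=C/C=C/C(C)=C/C=C/C=C(C)/C=C/C=C(\C)[C@@H]1C=C2C(C)(C)C[C@H](O)C[C@@]2(C)O1 | target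

**Step count and risks**

Total step count: 17. Longest linear sequence: 10 steps (15 to 27, steps 8 to 17).

Steps most likely to fail:

1. Step 6. The C–H oxidation may lose chemoselectivity, through attack of the oxidant on the iodo-diene or on the doubly allylic C6'–H, and the enone may suffer double-bond migration on work-up. The fallback sets out from 8 and comes back at 14; it introduces the ring oxygen before the iodo-diene exists, on the ketone-protected ring. 8 is ketalised (ethylene glycol, HC(OMe)3, cat. TsOH) to the dioxolane F1. Allylic oxidation (t-BuOOH, NaOCl, K2CO3, MeCN, or CrO3·3,5-dimethylpyrazole) gives the enone ketal F2. LiBH(s-Bu)3 gives the trans alcohol F3, and TBSCl with imidazole gives the silyl ether F4. Pyridinium p-toluenesulfonate in wet acetone frees the methyl ketone F5. The conditions of step 4 give, through the enol phosphate F6, the silyloxy enyne F7. The conditions of step 5 give, through the alkenylalane F8, the silyloxy dienyl iodide F9, and Bu4NF then returns 14.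

2. Step 14. The closure on C8 lacks facial discrimination, and re-ionisation of the product can erode the wanted (8S) epimer. The fallback sets out from 20 and comes back at 22; it sets C8 by chirality transfer in place of a cation closure. 20 is homologated with dimethyl (1-diazo-2-oxopropyl)phosphonate and K2CO3 in MeOH (Seyferth–Gilbert homologation) to the ethynyl oxirane F10. Pd(PPh3)4-catalysed coupling with Me3SiC≡CZnCl opens the oxirane by anti-SN2' substitution and gives the allenynol F11, with the alkynyl group on C8 on the face opposite to the departed C6–O bond. AgNO3 in acetone (or catalytic AuCl3) then adds O5 to C8 with axis-to-centre transfer; by this geometry C9 should end up cis to the C5 methyl, that is (8S), which delivers 22.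

3. Step 17. The boronate may be activated too early (homocoupling, scrambling of the two iodides), the linchpin may undergo protodestannylation or protodeborylation, and the polyene may isomerise during the long one-pot sequence. The fallback sets out from 6 and 14 and comes back at 26; it is an iterative sequence without tin and without chemoselection between two metals. 6 and 14 are joined in a separate Suzuki–Miyaura coupling (Pd(PPh3)4, aqueous Cs2CO3, THF) to the C25 hexaenal F12. A second Takai–Utimoto olefination with 5, CrCl2 and LiI converts its aldehyde into 26, now isolated. An ordinary Suzuki–Miyaura coupling of 26 with 25 then gives 27.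

**Further compounds**

F1 | step 6 | 2-methyl-2-{(E)-2-[(1R)-2,6,6-trimethylcyclohex-2-en-1-yl]ethenyl}-1,3-dioxolane | CC1=CCCC(C)(C)[C@H]1/C=C/C1(C)OCCO1
F2 | step 6 | (4R)-3,5,5-trimethyl-4-[(E)-2-(2-methyl-1,3-dioxolan-2-yl)ethenyl]cyclohex-2-en-1-one | CC1=CC(=O)CC(C)(C)[C@H]1/C=C/C1(C)OCCO1
F3 | step 6 | (1R,4R)-3,5,5-trimethyl-4-[(E)-2-(2-methyl-1,3-dioxolan-2-yl)ethenyl]cyclohex-2-en-1-ol | CC1=C[C@H](O)CC(C)(C)[C@H]1/C=C/C1(C)OCCO1
F4 | step 6 | tert-butyldimethylsilyl ether of F3 | CC1=C[C@H](O[Si](C)(C)C(C)(C)C)CC(C)(C)[C@H]1/C=C/C1(C)OCCO1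
F5 | step 6 | (3E)-4-[(1R,4R)-4-(tert-butyldimethylsilyloxy)-2,6,6-trimethylcyclohex-2-en-1-yl]but-3-en-2-one | CC1=C[C@H](O[Si](C)(C)C(C)(C)C)CC(C)(C)[C@H]1/C=C/C(C)=O
F6 | step 6 | diethyl (3E)-4-[(1R,4R)-4-(tert-butyldimethylsilyloxy)-2,6,6-trimethylcyclohex-2-en-1-yl]buta-1,3-dien-2-yl phosphate (not isolated) | CC1=C[C@H](O[Si](C)(C)C(C)(C)C)CC(C)(C)[C@H]1/C=C/C(=C)OP(=O)(OCC)OCC
F7 | step 6 | tert-butyl{[(1R,4R)-4-[(1E)-but-1-en-3-yn-1-yl]-3,5,5-trimethylcyclohex-2-en-1-yl]oxy}dimethylsilane | CC1=C[C@H](O[Si](C)(C)C(C)(C)C)CC(C)(C)[C@H]1/C=C/C#C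
F8 | step 6 | dimethylalane from carboalumination of F7 (not isolated) | CC1=C[C@H](O[Si](C)(C)C(C)(C)C)CC(C)(C)[C@H]1/C=C/C(C)=C/[Al](C)C
F9 | step 6 | tert-butyldimethylsilyl ether of 14 | CC1=C[C@H](O[Si](C)(C)C(C)(C)C)CC(C)(C)[C@H]1/C=C/C(C)=C/I
F10 | step 14 | (1R,4S,6R)-4-(tert-butyldimethylsilyloxy)-1-ethynyl-2,2,6-trimethyl-7-oxabicyclo[4.1.0]heptane | C#C[C@@]12O[C@]1(C)C[C@@H](O[Si](C)(C)C(C)(C)C)CC2(C)C
F11 | step 14 | (1R,4S)-4-(tert-butyldimethylsilyloxy)-1,3,3-trimethyl-2-[4-(trimethylsilyl)but-1-en-3-yn-1-ylidene]cyclohexan-1-ol, allene axis (R), alkynyl group on the face of the silyloxy group | C[Si](C)(C)C#CC=[C@@]=C1C(C)(C)C[C@H](O[Si](C)(C)C(C)(C)C)C[C@@]1(C)O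
F12 | step 17 | (2E,4E,6E,8E,10E,12E)-13-[(1R,4R)-4-hydroxy-2,6,6-trimethylcyclohex-2-en-1-yl]-2,7,11-trimethyltrideca-2,4,6,8,10,12-hexaenal | CC1=C[C@H](O)CC(C)(C)[C@H]1/C=C/C(C)=C/C=C/C(C)=C/C=C/C=C(C)/C=O
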